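The runs were computed on assumed constants.

The easy step is the autumn run: with [reagent] charged at 0.12 M, starting material reads 87.7% at 40.0 min.

| setting | autumn | south-east | south | east | north-west | south-west |
|---|---|---|---|---|---|---|
| starting material | 0.10 M | 0.10 M | 0.10 M | 0.10 M | 0.10 M | 0.10 M |
| reagent | 0.12 M | 0.120 M | 0.250 M | 0.500 M | 1.00 M | 2.00 M |
| second substrate | 0.034 M | 0.0500 M | 0.0500 M | 0.0500 M | 0.0500 M | 0.0500 M |
| third substrate | 0.10 M | 0.100 M | 0.100 M | 0.100 M | 0.100 M | 0.100 M |
| remark | run made earlier |  |  |  |  |  |
| time |  | 2.0 h | 2.0 h | 2.0 h | 2.0 h | 2.0 h |

- autumn (time / min: target / %, starting material / %): 8.00: 2.9, 97.3; 15.0: 5.3, 94.5; 25.0: 7.5, 91.4; 30.0: 8.8, 90.4; 40.0: 11.7, 87.7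

(readings scatter by 0.5 percentage points)

- "hardly changes" means that all values lie within two and a half points (for a concentration: within two and a half percent of the largest)

* amount of target at the end, in percent of the starting material charged for south-east, south, east, north-west, south-west, in this order
* the shape of the row from first to last (falls all the way / falls, then rises / rises all the way / rises, then falls / hardly changes)

From that last reading, with reagent held at its charge, I get 0.0273 M⁻¹ min⁻¹, a value that carries the scatter of the reading. I call it the turnover constant, the e-foldings of starting material per minute per molar of reagent. Multiplied by [reagent] it is a pseudo-first-order constant; multiplied also by the time it is a turnover count. The autumn run has a single reagent charge, so first order in reagent is my assumption.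

Now the ledger, assuming that each substrate takes reagent mole for mole. In south-east, 0.120 M of reagent faces claims of 0.250 M, so reagent is the limiting reagent there. With reagent held at its charge, a count of 0.394 pays starting material 0.0325 M. No reading covers second substrate and third substrate, so I book them at the same constant, 0.0488 M together. On this reckoning the south-east books close with 0.0386 M of reagent on hand, less than the charge, so I put south-east target below the count's 32.5%. The same count, with reagent again held at its charge, turns over 56.0% of the starting material in south, and in south-west, at a count of 6.56, it turns over 99.9%. I commit to a rising row, though the autumn run reaches a count of just 0.131.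

The forecast gives 34%, 45%, 49%, 50% and 50%, and its shape is: rises all the way. It adds that “side reactions at high reagent remain possible”. We agree on the shape and part at the top, where its row levels off and mine climbs.

The flasks give 22.2%, 39.1%, 56.7%, 62.0% and 46.9%; the shape is: rises, then falls.

    starting material + reagent → target (k = 0.0545 M⁻¹ min⁻¹)
    third substrate + reagent → third product (k = 0.0245 M⁻¹ min⁻¹)
    reagent ⇌ dormant form (K = 0.940, k = 0.403 min⁻¹)
    second substrate + reagent → second product (k = 0.0301 M⁻¹ min⁻¹)
    target ⇌ isomer of the product (K = 0.271, k = 0.00576 min⁻¹)
    reagent + target → over-reaction product (k = 0.00636 M⁻¹ min⁻¹)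

Starting material in south-east stands at 73.0% against the count's 67.5%, and in south-west at 0.226% against 0.141%. At the end of south-east, target is made 3.51 times faster than it is used, each step taken net, and over-reaction product stands at 0.451%. At the end of south-west, over-reaction product stands at 39.2% beside target at 46.9%. The row turns at a charged [reagent] of 0.85 M, a count of 2.79, with target at 62.7%.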